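## Structural features

The target is an unsymmetrical dimer of two 6,8-dioxygenated 7-methoxy-3-methylisochroman-1-one units, each a benzene ring fused to a six-membered lactone. A single ether oxygen joins the benzylic carbon C4 of one unit (unit A, free hydroxyls at C6 and C8) to the aromatic carbon C6 of the other (unit B, free secondary hydroxyl at its own C4 and free phenol at C8). Each unit has two adjacent stereocentres, C3 (R, methyl-bearing, bound to the lactone oxygen) and C4 (S, benzylic, oxygen-bearing). In both units the methyl group and the C4 oxygen are trans on the lactone ring, and there are no other stereocentres. The fragile points are the secondary benzylic C4–O bonds (hydrogenolysis, ionization, elimination to the isocoumarin), the lactone of unit B next to its C4 hydroxyl (base-induced translactonization to a five-membered phthalide), and the electron-rich phenols. The real difficulty is to draw two differently functionalized monomers from one stock, one a C4 electrophile of the right stereochemical sense and one nucleophilic only at O6, and to form the hindered benzylic aryl ether with control at C4. A second difficulty is the penta-substituted benzene ring: the carbon that must carry the side chain, C4a, is the position least activated by the three ring oxygens. The key step uses exactly this atom, because C4a is the only unsubstituted position ortho to the carboxyl-bearing carbon C8a, so that a carboxylate-bound palladium reaches it and joins it to the CH2 of an epoxide whose methine becomes C3.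

## Logic of the disconnections

16 ⇒ 15 ⇒ 14. Two protecting-group bonds are added back: the O–Si bond on the C4 oxygen of unit B and the two O–acetyl bonds on O6 and O8 of unit A. The C4 hydroxyl of unit B stays silylated while an amine is present and is freed last by a weakly acidic fluoride source. This keeps a free C4 alkoxide away from the neighbouring lactone. Neither forward step may touch the lactones or the benzylic aryl ether.

14 ⇒ 13 + 10. The benzylic C4–O ether bond (C4 of unit A to O6 of unit B) is cut, the only bond joining the halves. This gives two monomers of one skeleton, 13 as carbon electrophile and 10 as oxygen nucleophile. A phenol displaces an activated secondary alcohol with inversion, so 13 must have its C4 hydroxyl cis to the C3 methyl (4R) to give the trans (4S) ether. 10 must offer only O6: its C4 hydroxyl is silylated, and O8 can stay free because its hydrogen bond to the lactone carbonyl makes it a much poorer acid than O6, which is para to that carbonyl.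

13 ⇒ 11 ⇒ 8 (through 12). The C4–O bond of 13 is traced to the epimeric alcohol 8 by an ester formed with inversion and then removed. The solvolysis that introduces the C4 oxygen gives the trans alcohol, right for unit B but wrong for the electrophile. The chloroacetate is chosen because thiourea removes it without disturbing aryl acetates.

10 ⇒ 9 ⇒ 8. The O–Si bond at C4 and the two phenolic O–acetyl bonds are adjusted. The gain is that 8 serves both halves. The demand is a deacetylation that stops at the aryl esters, hence aminolysis rather than alkoxide.

8 ⇒ 7 ⇒ 6. The C4–O bond is replaced by C4–Br and then by C4–H. C4 is the only benzylic methylene of 6, and the lactone carbonyl and two acetoxy groups make the ring poor enough for radical substitution at C4 to outrun ionic bromination at C5. The forward demands are mono-bromination and capture of the benzylic cation by water anti to the C3 methyl.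

6 ⇒ 3 + 4 (through 5). Two bonds of the lactone ring are cut together, C4a–C4 and C1–O2. This removes the heterocycle and the C3 stereocentre at once and leaves a benzoic acid and a three-carbon chiral epoxide. The forward step must functionalize the single C–H ortho to the carboxyl group of 3, open 4 only at CH2, and let 5 close. Acetyl groups rather than benzyl ethers are placed on O2 and O4 of 3. Benzyl ethers would have to be exchanged after the annulation, since they do not survive radical bromination and cannot be hydrogenolysed at the end without risk to the benzylic C4–O bonds. Acetates deactivate the ring for the bromination, last until the coupling and leave under mild aminolysis, which saves the exchange steps.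

3 ⇒ 2 ⇒ 1. The O–acetyl bonds are cut, then the aryl–carboxyl bond. In 1 the two equivalent positions ortho to one hydroxyl and para to the other are the only activated ones, so carboxylation should give one acid.

## Other disconnections considered

Alternative 1: The benzene ring is cut at C4a–C5 and C8–C8a, together with the lactone bond C1–O2.
- **Forward step:** the tetra-oxygenated diene A3 (1,2-dimethoxy-1,3-bis(trimethylsilyloxy)buta-1,3-diene) would add to the chiral ynoate A2 (methyl (4S,5R)-4-(tert-butyldimethylsilyloxy)-5-(trimethylsilyloxy)hex-2-ynoate). The adduct would aromatize by loss of methanol, and acidic work-up would strip the labile silyl groups so that the freed secondary hydroxyl closes the lactone. The product A1 is the same compound as 10.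
- **In favour:** polarity fixes the regiochemistry (the CH2 end of A3 goes to the β-carbon of A2). All ring oxygens, both stereocentres and the C4 oxygen arrive in the two components, so no benzylic bromination and no C4 cation are needed. On this point the alternative is better than the chosen plan.
- **Against:** A2 needs an anti-selective propiolate addition to a protected lactaldehyde of the less common (R) series, where Felkin control is seldom complete, and then differential silylation. A3 is a moisture-sensitive ketene acetal. The thermal cycloaddition of a hindered γ-silyloxy ynoate needs heat, which invites silyl migration and elimination.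
- **Comparison:** structurally it supplies unit B only. Unit A (13) needs the C4 epimer as a free alcohol with capped phenols, so a second diastereomer of A2 or an inversion with reprotection would be required, whereas 8 feeds both halves in the chosen plan. Mechanistically it replaces a catalytic C–H functionalization by a stoichiometric pericyclic construction of the arene. In step count the two are about equal as far as 10, and the chosen plan is shorter for the dimer.

Alternative 2: The lactone is cut at C3–O2 and the benzylic oxygen at C4–O, back to the achiral styrene ester A5 (methyl 3-methoxy-2,4-bis(pivaloyloxy)-6-[(Z)-prop-1-enyl]benzoate).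
- **Forward step:** a lactate-derived chiral aryl iodine diacetate (trivalent iodine) with a boron Lewis acid and acetic acid would add to one alkene face. The ester oxygen would close the six-membered ring at C3 with loss of the ester methyl, and acetate would enter at C4. The two oxygens would be delivered in a net syn sense (anti opening, then displacement of the aryliodanyl group with inversion), so the (Z)-alkene would give the trans lactone A4 ((3R,4S)-4-acetoxy-7-methoxy-3-methyl-6,8-bis(pivaloyloxy)isochroman-1-one).
- **In favour:** ring, both stereocentres and the C4 oxygen are made in one step from an achiral substrate, with no radical and no free cation. In stereochemical economy this is better than bromination, solvolysis and inversion.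
- **Against:** the absolute configuration rests on reagent control by a stoichiometric chiral iodane, and any minor enantiomer would reappear after coupling as diastereomeric dimers. Closure to the five-membered phthalide and oxidation of the ring compete, hence the heavy acylation. A5 still needs a carbon substituent at the same unreactive ortho position as 3 and then a (Z)-selective olefination.
- **Comparison:** structurally A4 fits unit B only after the pivalates are removed beside the C4 acetate, and unit A again needs the C4 epimer. On mechanism the two plans stand equal, both resting on known reaction types. In step economy no saving is expected, because what is gained after the ring closure is spent on A5.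

Alternative 3: The lactone is cut at C1–O2 and O2–C3, that is, the ring oxygen is removed, which leads to the racemic indanone A7 (5,7-dihydroxy-6-methoxy-2-methylindan-1-one).
- **Forward step:** a Baeyer–Villiger monooxygenase with cofactor recycling would insert oxygen between the carbonyl carbon and the methyl-bearing carbon of one enantiomer, while the other racemizes through its enol (dynamic kinetic resolution). The product would be A6 ((R)-6,8-dihydroxy-7-methoxy-3-methylisochroman-1-one), the diphenol corresponding to 6.
- **In favour:** no precious metal, no chiral reagent, water as solvent, and a substrate that should be reachable from 1 in about two operations. In reagent cost it is better than the chosen plan, and in step count to the lactone core it is its equal.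
- **Against:** acceptance of a tri-oxygenated indanone with free phenols, the level of enantioselection, and the choice between alkyl migration (wanted) and aryl migration (giving the isomeric 3,4-dihydrocoumarin) would all need enzyme screening. The phenolic ketone is prone to air oxidation at the pH needed for racemization, and such biotransformations run dilute.
- **Comparison:** structurally nothing is gained downstream, since A6 has the same C4 methylene as 6 and would need acetylation before the same later steps. Mechanistically the enzyme must prove its selectivity, whereas the chosen plan takes C3 from 4 with nothing to prove.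

Key step: step 3

Remark: the two bicycles are called unit A (etherified at its C4) and unit B (etherified at its O6), each numbered as an isochroman-1-one; the C4 configuration of bromide 7 is assumed to be immaterial because step 5 ionizes that centre.

## Route

Step 1
Reactants: 1 2-methoxyresorcinol (2-methoxybenzene-1,3-diol)
Product: 2 2,4-dihydroxy-3-methoxybenzoic acid
Conditions: KHCO3, CO2 (5 bar), H2O, 110 °C; then aq. HCl
Reagents that add atoms: carbon dioxide, O=C=O
Why: Kolbe–Schmitt carboxylation of a resorcinol: the phenoxide attacks CO2 ortho to one hydroxyl and para to the other, the only activated type of position in 1 (C4 and C6 are equivalent), and the ortho-hydroxy acid is held as its chelated salt.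

Step 2
Reactants: 2 2,4-dihydroxy-3-methoxybenzoic acid
Product: 3 2,4-diacetoxy-3-methoxybenzoic acid
Conditions: Ac2O, H2SO4 (cat.), 60 °C; then H2O
Reagents that add atoms: acetic anhydride, CC(=O)OC(C)=O
Why: Acid-catalysed O-acetylation of both phenols (the aspirin reaction); any mixed carboxylic anhydride is hydrolysed in the aqueous quench while the aryl acetates remain.

Step 3
Reactants: 3 2,4-diacetoxy-3-methoxybenzoic acid; 4 (R)-propylene oxide [(2R)-2-methyloxirane]
Product: 6 (R)-6,8-diacetoxy-7-methoxy-3-methylisochroman-1-one, via ring-opened hydroxy acid 5 (not isolated)
Conditions: Pd(OAc)2 (5 mol%), N-acetyl-L-tert-leucine (15 mol%), KOAc (1 equiv), 4 (3 equiv), (CF3)2CHOH, 30 °C, sealed vessel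
Reagents that add atoms: none
Why: The reaction type is known: Pd(OAc)2-catalysed, carboxylate-directed ortho C–H alkylation of benzoic acids with terminal epoxides to give 3-substituted isochroman-1-ones. The potassium carboxylate of 3 binds divalent palladium and the N-acetyl amino acid ligand serves as internal base in a concerted metalation–deprotonation at C6–H, giving a five-membered aryl palladacycle. The aryl–palladium bond then opens 4 at its unsubstituted CH2 in an SN2 manner without change in the oxidation state of the metal, which forms C4a–C4, and protonolysis releases hydroxy acid 5 and the catalyst. Acid 5 closes in the fluoroalcohol by attack of its secondary hydroxyl on the carboxyl carbon (6-exo-trig acyl substitution), forming C1–O2 and the one new ring. No stereocentre is created: C3 is the epoxide methine, whose C–O bond is never broken, so the (R) configuration of 4 passes unchanged into 6. Site selectivity at the arene is secured by the substrate, since C6–H is the only C–H ortho to the carboxylate and C5–H lies outside the reach of the palladacycle. Regioselectivity at the epoxide (CH2 over CH) follows from the steric demand of the SN2 opening, and ligand-accelerated C–H cleavage should outrun O-alkylation of the carboxylate. The acetoxy groups are weaker donors than ethers, but C6 stays para to the methoxy group, which should keep the aryl–palladium carbon nucleophilic enough.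

Step 4
Reactants: 6 (R)-6,8-diacetoxy-7-methoxy-3-methylisochroman-1-one
Product: 7 (3R,4S)-6,8-diacetoxy-4-bromo-7-methoxy-3-methylisochroman-1-one (trans)
Conditions: NBS (1.05 equiv), AIBN (cat.), PhCF3, 80 °C
Reagents that add atoms: N-bromosuccinimide, O=C1CCC(=O)N1Br
Why: Wohl–Ziegler radical bromination at the only benzylic methylene; the two acetoxy groups and the lactone carbonyl leave the ring too electron-poor for ionic bromination at C5. Bromine transfer to the planar benzylic radical anti to the C3 methyl should favour the trans bromide (4S), but this centre is ionized in step 5 and its configuration is not relied upon.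

Step 5
Reactants: 7 (3R,4S)-6,8-diacetoxy-4-bromo-7-methoxy-3-methylisochroman-1-one
Product: 8 (3R,4S)-6,8-diacetoxy-4-hydroxy-7-methoxy-3-methylisochroman-1-one (trans)
Conditions: Ag2CO3, acetone–H2O (4:1), 20 °C, dark
Reagents that add atoms: water, O
Why: Silver-assisted SN1 hydrolysis of a benzylic bromide: Ag+ abstracts bromide and water captures the flat benzylic cation on the face away from the C3 methyl, which sets C4 as S (trans). The carbonate takes up the acid, so aryl acetates and lactone should persist.

Step 6
Reactants: 8 (3R,4S)-6,8-diacetoxy-4-hydroxy-7-methoxy-3-methylisochroman-1-one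
Product: 9 (3R,4S)-6,8-diacetoxy-4-(tert-butyldimethylsilyloxy)-7-methoxy-3-methylisochroman-1-one
Conditions: TBSOTf, 2,6-lutidine, CH2Cl2, −78 to 0 °C
Reagents that add atoms: tert-butyldimethylsilyl trifluoromethanesulfonate, CC(C)(C)[Si](C)(C)OS(=O)(=O)C(F)(F)F
Why: Standard silylation of a hindered secondary alcohol with a silyl triflate and a non-nucleophilic base; no bond to C4 is broken, so its configuration is retained.

Step 7
Reactants: 9 (3R,4S)-6,8-diacetoxy-4-(tert-butyldimethylsilyloxy)-7-methoxy-3-methylisochroman-1-one
Product: 10 (3R,4S)-4-(tert-butyldimethylsilyloxy)-6,8-dihydroxy-7-methoxy-3-methylisochroman-1-one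
Conditions: pyrrolidine (5 equiv), CH2Cl2, 0 to 20 °C; aq. citric acid work-up
Reagents that add atoms: none
Why: Aminolysis of aryl esters: a secondary amine is acylated rapidly by phenyl acetates, whose phenoxide is a good leaving group, while the lactone and the silyl ether are inert under these alkoxide-free conditions.

Step 8
Reactants: 8 (3R,4S)-6,8-diacetoxy-4-hydroxy-7-methoxy-3-methylisochroman-1-one
Product: 11 (3R,4R)-6,8-diacetoxy-4-(chloroacetoxy)-7-methoxy-3-methylisochroman-1-one (cis)
Conditions: ClCH2CO2H, PPh3, DIAD, THF, 0 to 20 °C
Reagents that add atoms: chloroacetic acid, OC(=O)CCl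
Why: Mitsunobu esterification: chloroacetate displaces the alkoxyphosphonium ion of 8 in an SN2 step, which inverts C4 from S to R (cis). Chloroacetic acid is acidic enough for hindered secondary alcohols, and since the leaving group of 8 is cis to H3 no anti-periplanar elimination is available.

Step 9
Reactants: 11 (3R,4R)-6,8-diacetoxy-4-(chloroacetoxy)-7-methoxy-3-methylisochroman-1-one
Product: 13 (3R,4R)-6,8-diacetoxy-4-hydroxy-7-methoxy-3-methylisochroman-1-one (cis), via isothiouronium ester 12 (not isolated)
Conditions: thiourea, NaHCO3, Bu4NI (cat.), THF, 50 °C
Reagents that add atoms: none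
Why: Thiourea dechloroacetylation: sulfur displaces chloride to give 12, whose nitrogen attacks the ester carbonyl and releases the C4 alcohol as a five-membered thiazolidinone forms. The C4–O bond is untouched (retention), and aryl acetates, lacking the α-chloride, are not addressed.

Step 10
Reactants: 13 (3R,4R)-6,8-diacetoxy-4-hydroxy-7-methoxy-3-methylisochroman-1-one; 10 (3R,4S)-4-(tert-butyldimethylsilyloxy)-6,8-dihydroxy-7-methoxy-3-methylisochroman-1-one
Product: 14 (3R,4S)-6,8-diacetoxy-4-{[(3R,4S)-4-(tert-butyldimethylsilyloxy)-8-hydroxy-7-methoxy-3-methyl-1-oxoisochroman-6-yl]oxy}-7-methoxy-3-methylisochroman-1-one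
Conditions: PPh3, DIAD, toluene–THF, 0 to 20 °C
Reagents that add atoms: none
Why: Mitsunobu etherification of a secondary benzylic alcohol with a phenol: the O6 phenol of 10 (para to the lactone carbonyl, the most acidic hydroxyl) protonates the betaine, and its phenoxide displaces the alkoxyphosphonium ion of 13 from the face anti to the C3 methyl, inverting C4 of unit A from R to S (trans). The O8 phenol of 10 is tied up in a hydrogen bond to the lactone carbonyl and its C4 hydroxyl is silylated, so only O6 should react.

Step 11
Reactants: 14 (the diacetate silyl ether dimer of step 10)
Product: 15 (3R,4S)-4-{[(3R,4S)-4-(tert-butyldimethylsilyloxy)-8-hydroxy-7-methoxy-3-methyl-1-oxoisochroman-6-yl]oxy}-6,8-dihydroxy-7-methoxy-3-methylisochroman-1-one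
Conditions: pyrrolidine (5 equiv), CH2Cl2, 0 to 20 °C; aq. citric acid work-up
Reagents that add atoms: none
Why: The same aryl-ester aminolysis as in step 7; the C4 hydroxyl of unit B is still silylated, so no alkoxide can attack the adjacent lactone, and the benzylic aryl ether is inert to the amine.

Step 12
Reactants: 15 (the silyl ether dimer of step 11)
Product: 16 (3R,4S)-4-{[(3R,4S)-4,8-dihydroxy-7-methoxy-3-methyl-1-oxoisochroman-6-yl]oxy}-6,8-dihydroxy-7-methoxy-3-methylisochroman-1-one (CNP0139537.5)
Conditions: HF·pyridine, THF–pyridine, 0 to 20 °C
Reagents that add atoms: none
Why: Fluoride-driven cleavage of the Si–O bond under weakly acidic conditions; no bond to a stereocentre is broken, and the absence of base avoids translactonization of the freed C4 hydroxyl.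

## Compound list

1 | 2-methoxyresorcinol | COc1c(O)cccc1O | starting material
2 | 2,4-dihydroxy-3-methoxybenzoic acid | COc1c(O)ccc(C(=O)O)c1O | intermediate
3 | 2,4-diacetoxy-3-methoxybenzoic acid | COc1c(OC(C)=O)ccc(C(=O)O)c1OC(C)=O | intermediate
4 | (R)-propylene oxide | C[C@@H]1CO1 | starting material
5 | 2,4-diacetoxy-6-[(2R)-2-hydroxypropyl]-3-methoxybenzoic acid | COc1c(OC(C)=O)cc(C[C@@H](C)O)c(C(=O)O)c1OC(C)=O | intermediate (not isolated)
6 | (R)-6,8-diacetoxy-7-methoxy-3-methylisochroman-1-one | COc1c(OC(C)=O)cc2c(c1OC(C)=O)C(=O)O[C@H](C)C2 | intermediate
7 | (3R,4S)-6,8-diacetoxy-4-bromo-7-methoxy-3-methylisochroman-1-one | COc1c(OC(C)=O)cc2c(c1OC(C)=O)C(=O)O[C@H](C)[C@H]2Br | intermediate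
8 | (3R,4S)-6,8-diacetoxy-4-hydroxy-7-methoxy-3-methylisochroman-1-one | COc1c(OC(C)=O)cc2c(c1OC(C)=O)C(=O)O[C@H](C)[C@H]2O | intermediate
9 | (3R,4S)-6,8-diacetoxy-4-(tert-butyldimethylsilyloxy)-7-methoxy-3-methylisochroman-1-one | COc1c(OC(C)=O)cc2c(c1OC(C)=O)C(=O)O[C@H](C)[C@H]2O[Si](C)(C)C(C)(C)C | intermediate
10 | (3R,4S)-4-(tert-butyldimethylsilyloxy)-6,8-dihydroxy-7-methoxy-3-methylisochroman-1-one | COc1c(O)cc2c(c1O)C(=O)O[C@H](C)[C@H]2O[Si](C)(C)C(C)(C)C | intermediate
11 | (3R,4R)-6,8-diacetoxy-4-(chloroacetoxy)-7-methoxy-3-methylisochroman-1-one | COc1c(OC(C)=O)cc2c(c1OC(C)=O)C(=O)O[C@H](C)[C@@H]2OC(=O)CCl | intermediate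
12 | (3R,4R)-6,8-diacetoxy-7-methoxy-3-methyl-1-oxoisochroman-4-yl (carbamimidoylsulfanyl)acetate hydrochloride | COc1c(OC(C)=O)cc2c(c1OC(C)=O)C(=O)O[C@H](C)[C@@H]2OC(=O)CSC(N)=[NH2+].[Cl-] | intermediate (not isolated)
13 | (3R,4R)-6,8-diacetoxy-4-hydroxy-7-methoxy-3-methylisochroman-1-one | COc1c(OC(C)=O)cc2c(c1OC(C)=O)C(=O)O[C@H](C)[C@@H]2O | intermediate
14 | (3R,4S)-6,8-diacetoxy-4-{[(3R,4S)-4-(tert-butyldimethylsilyloxy)-8-hydroxy-7-methoxy-3-methyl-1-oxoisochroman-6-yl]oxy}-7-methoxy-3-methylisochroman-1-one | COc1c(OC(C)=O)cc2c(c1OC(C)=O)C(=O)O[C@H](C)[C@H]2Oc1cc2c(c(O)c1OC)C(=O)O[C@H](C)[C@H]2O[Si](C)(C)C(C)(C)C | intermediate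
15 | (3R,4S)-4-{[(3R,4S)-4-(tert-butyldimethylsilyloxy)-8-hydroxy-7-methoxy-3-methyl-1-oxoisochroman-6-yl]oxy}-6,8-dihydroxy-7-methoxy-3-methylisochroman-1-one | COc1c(O)cc2c(c1O)C(=O)O[C@H](C)[C@H]2Oc1cc2c(c(O)c1OC)C(=O)O[C@H](C)[C@H]2O[Si](C)(C)C(C)(C)C | intermediate
16 | (3R,4S)-4-{[(3R,4S)-4,8-dihydroxy-7-methoxy-3-methyl-1-oxoisochroman-6-yl]oxy}-6,8-dihydroxy-7-methoxy-3-methylisochroman-1-one | COc1c(O)cc2c(c1O)C(=O)O[C@H](C)[C@H]2Oc1cc2c(c(O)c1OC)C(=O)O[C@H](C)[C@H]2O | target

## Step count and least certain steps

Total step count: 12. Longest linear sequence: 10 steps (steps 1 to 5, then either steps 6 and 7 or steps 8 and 9, then steps 10 to 12).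

**Step 3 (key step).**
- **Risk:** slow or incomplete C–H cleavage, because two acetoxy groups make the arene less electron-rich than the ether-substituted acids best suited to this reaction type. O-alkylation of the carboxylate by the epoxide and partial acetyl loss in the buffered fluoroalcohol would compete.
- **Fallback (sets out from 1, returns at 6):** directed ortho-metalation in place of C–H palladation. 1 would be converted with MOMCl and iPr2NEt into 2-methoxy-1,3-bis(methoxymethoxy)benzene F1. Lithiation next to a MOM ether (n-BuLi, THF, 0 °C) and trapping with diethylcarbamoyl chloride would give N,N-diethyl-3-methoxy-2,4-bis(methoxymethoxy)benzamide F2. Amide-directed lithiation at the only position ortho to the amide (s-BuLi, TMEDA, −78 °C) and BF3·OEt2-assisted opening of 4 at CH2 would give N,N-diethyl-6-[(2R)-2-hydroxypropyl]-3-methoxy-2,4-bis(methoxymethoxy)benzamide F3. Hot methanolic HCl would lactonize the hydroxy amide and remove both MOM groups to give (R)-6,8-dihydroxy-7-methoxy-3-methylisochroman-1-one F4, and Ac2O–pyridine would return the sequence to 6.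

**Step 4.**
- **Risk:** ionic bromination of the ring at C5, a second bromination at C4, or HBr-promoted elimination towards the isocoumarin, since a reactive benzylic halide is formed at 80 °C.
- **Fallback (sets out from 6, returns at 13):** change of oxidation level at C4 instead of halogenation. Aerobic benzylic oxidation (N-hydroxyphthalimide (cat.), Co(OAc)2 (cat.), O2, MeCN, 60 °C) would give (R)-6,8-diacetoxy-7-methoxy-3-methylisochromane-1,4-dione F5. Reduction at low temperature (NaBH4, CeCl3, MeOH–CH2Cl2, −78 °C), with hydride entering anti to the C3 methyl, would give the cis alcohol 13 directly. 8 would then come from 13 by the inversion described under step 5. The weak point is enolization of the ketone towards C3, so the dione would be reduced without storage.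

**Step 5.**
- **Risk:** insufficient facial discrimination in the capture of the cation, or proton loss from C3 to the isocoumarin. A cis epimer formed here is not lost, since it is 13.
- **Fallback (sets out from 7, returns at 11 and, for unit B, at 8):** substitution without a cation. Displacement of the trans bromide with ClCH2CO2Cs in DMF at 20 °C (SN2, inversion) would give 11 directly, and step 9 then 13. For unit B, 13 would be inverted by a Mitsunobu reaction with chloroacetic acid to (3R,4S)-6,8-diacetoxy-4-(chloroacetoxy)-7-methoxy-3-methylisochroman-1-one F6, whose chloroacetate would be removed with thiourea as in step 9 to give 8.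

**Step 10.**
- **Risk:** elimination from the alkoxyphosphonium ion of 13 (its leaving group is anti to H3) towards the isocoumarin, alkylation of the reduced azodicarboxylate in place of the hindered phenoxide, or acetyl transfer from the aryl acetates of 13 to the phenoxide of 10.
- **Fallback (sets out from 7 and 10, returns at 14):** silver-promoted etherification in place of the redox condensation. 7 and 10 would be combined with Ag2O and 4 Å molecular sieves in CH2Cl2–MeCN in the dark. The silver phenoxide of 10 would capture the benzylic cation–bromide pair on the face anti to the C3 methyl, giving 14 with overall retention from the trans bromide. No new compound is involved.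

## Further compounds

F1 | step 3 | 2-methoxy-1,3-bis(methoxymethoxy)benzene | COCOc1cccc(OCOC)c1OC
F2 | step 3 | N,N-diethyl-3-methoxy-2,4-bis(methoxymethoxy)benzamide | CCN(CC)C(=O)c1ccc(OCOC)c(OC)c1OCOC
F3 | step 3 | N,N-diethyl-6-[(2R)-2-hydroxypropyl]-3-methoxy-2,4-bis(methoxymethoxy)benzamide | CCN(CC)C(=O)c1c(C[C@@H](C)O)cc(OCOC)c(OC)c1OCOC
F4 | step 3 | (R)-6,8-dihydroxy-7-methoxy-3-methylisochroman-1-one | COc1c(O)cc2c(c1O)C(=O)O[C@H](C)C2
F5 | step 4 | (R)-6,8-diacetoxy-7-methoxy-3-methylisochromane-1,4-dione | COc1c(OC(C)=O)cc2c(c1OC(C)=O)C(=O)O[C@H](C)C2=O
F6 | step 5 | (3R,4S)-6,8-diacetoxy-4-(chloroacetoxy)-7-methoxy-3-methylisochroman-1-one | COc1c(OC(C)=O)cc2c(c1OC(C)=O)C(=O)O[C@H](C)[C@H]2OC(=O)CCl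
F0 | step 10 | none | none
A1 | alternative 1 | (3R,4S)-4-(tert-butyldimethylsilyloxy)-6,8-dihydroxy-7-methoxy-3-methylisochroman-1-one | COc1c(O)cc2c(c1O)C(=O)O[C@H](C)[C@H]2O[Si](C)(C)C(C)(C)C
A2 | alternative 1 | methyl (4S,5R)-4-(tert-butyldimethylsilyloxy)-5-(trimethylsilyloxy)hex-2-ynoate | COC(=O)C#C[C@H](O[Si](C)(C)C(C)(C)C)[C@@H](C)O[Si](C)(C)C
A3 | alternative 1 | 1,2-dimethoxy-1,3-bis(trimethylsilyloxy)buta-1,3-diene (double-bond geometry not defined) | COC(O[Si](C)(C)C)=C(OC)C(=C)O[Si](C)(C)C
A4 | alternative 2 | (3R,4S)-4-acetoxy-7-methoxy-3-methyl-6,8-bis(pivaloyloxy)isochroman-1-one | COc1c(OC(=O)C(C)(C)C)cc2c(c1OC(=O)C(C)(C)C)C(=O)O[C@H](C)[C@H]2OC(C)=O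
A5 | alternative 2 | methyl 3-methoxy-2,4-bis(pivaloyloxy)-6-[(Z)-prop-1-enyl]benzoate | COC(=O)c1c(/C=C\C)cc(OC(=O)C(C)(C)C)c(OC)c1OC(=O)C(C)(C)C
A6 | alternative 3 | (R)-6,8-dihydroxy-7-methoxy-3-methylisochroman-1-one | COc1c(O)cc2c(c1O)C(=O)O[C@H](C)C2
A7 | alternative 3 | 5,7-dihydroxy-6-methoxy-2-methylindan-1-one (racemic) | COc1c(O)cc2c(c1O)C(=O)C(C)C2
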